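**Plan**

1. Retrosynthesis: cut C11–C12 (aldol condensation of a left-half C1 ketone, enolised at C11, with a right-half C12 aldehyde), then C1–CH3, C13–C14 (same aldol tactic with glyoxal monoacetal), C24–CH3 (ketone → methylene → epoxide → methyl), and in each seven-membered ring C17–C18, C18–C19 and one C19–CH3 (left: C8–C7, C7–C6, C6–CH3).
2. Enabling feature: both oxepanes contain O–C(CH3)2–C(=O or OH)–CH2 (O20–C19–C18–C17 and O5–C6–C7–C8). Without C18 (C7) and one methyl this is a six-membered enol ether O20–C19(CH3)=C17 trans-fused to the cyclohexane, so one dihydropyran serves both halves.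
3. Forward: purchased cyclohexane ketal ketone → quaternary C15 by chiral-imine Michael addition → δ-lactone ring (O20–C21) → 2-methyl dihydropyran → one-carbon ring enlargement to bromo-oxepene 12, the last common intermediate.
4. 12 is divided into a left half (C7 ketone → alcohol, C2=C3 enone) and a right half (C22=C23 enone, C13–C12 chain, C24 carbinol). After union at C11–C12, C1 is methylated and acetylated, C18 is unmasked from the bromoalkene and O7 is freed.
5. Stereochemistry: C15/C10 from (S)-1-phenylethylamine; C21/C4 and C7 from (R)-CBS reductions; C14 and C11 by protonation anti to the axial angular methyl; C24 by equatorial epoxidation of an exocyclic methylene; C1 by equatorial methyl attack on the ketone.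

Key step: step 5

Remark (numbering): backbone atoms are numbered C1–C24 along the target SMILES, methyl and acetyl carbons skipped. Common intermediates carry right-half locants C14–C24, which correspond to left-half C11→C1 in reverse order (C15≡C10, C18≡C7, C21≡C4, C24≡C1). The target is 1R,4S,7S,10S,11S,14S,15S,21S,24S.
Remark (assumption): 7-methyl-1,4-dioxaspiro[4.5]decan-8-one and monomeric, dried 2,2-dimethoxyacetaldehyde are taken as purchasable.
Remark (design): the ring-expansion substrate carries neither the C13–C12 chain nor the tertiary carbinol (C24 is a dioxolane), so that one ring-expanded compound feeds both halves. The alkylidene geometry of 26 and 35 is drawn Z and is lost on reduction.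

**Route**

Step 1
Reactants: 1 7-methyl-1,4-dioxaspiro[4.5]decan-8-one (racemic); 2 methyl acrylate
Product: 5 methyl 3-[(7S)-7-methyl-8-oxo-1,4-dioxaspiro[4.5]decan-7-yl]propanoate, via ketimine 3 (not isolated), via adduct imine 4 (not isolated)
Conditions: (S)-1-phenylethylamine, TsOH (cat.), toluene, reflux (Dean–Stark); 2, THF, 50 °C; 10% aq. AcOH, rt
Reagents that add atoms: none
Why: Chiral-imine (d'Angelo-type) Michael alkylation: the more substituted secondary enamine tautomer of 3 adds to the acrylate through a chair-like aza-ene transition state on the face away from the phenyl group, which sets the quaternary C15, and mild hydrolysis frees the ketone without touching the dioxolane.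

Step 2
Reactants: 5 keto ester
Product: 7 trans-fused δ-lactone (15S,21S), via hydroxy ester 6 (not isolated)
Conditions: (R)-Me-CBS (20 mol %), BH3·SMe2, THF, −20 °C; aqueous work-up; PPTS (cat.), toluene, 80 °C
Reagents that add atoms: none
Why: CBS reduction in which the quaternary C15 is the large and C22H2 the small group should give the (21S)-carbinol (OH cis to the C15 methyl, trans to the ester arm) under reagent control, and the trans hydroxy ester then lactonises; material from the minor enantiomer of 5 should end as the separable cis-fused lactone.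

Step 3
Reactants: 7 lactone
Product: 8 cyclic ketene acetal triflate (C17=C19–OTf)
Conditions: KHMDS, PhNTf2, THF–HMPA, −78 °C
Reagents that add atoms: N-phenyl-bis(trifluoromethanesulfonimide), O=S(=O)(N(c1ccccc1)S(=O)(=O)C(F)(F)F)C(F)(F)F
Why: Kinetic O-sulfonylation of the lactone potassium enolate is the standard conversion of a lactone into an enol triflate coupling partner and touches no stereocentre.

Step 4
Reactants: 8 ketene acetal triflate
Product: 9 trans-fused 2-methyl dihydropyran, O20–C19(CH3)=C17
Conditions: Me2CuLi, Et2O–THF, −78 → −20 °C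
Reagents that add atoms: lithium dimethylcuprate, [Li+].C[Cu-]C
Why: Enol triflate–cuprate coupling replaces triflate by methyl without moving the double bond, so the endocyclic enol ether needed for the ring enlargement is formed regiospecifically.

Step 5
Reactants: 9 2-methyl dihydropyran; 10 bromoform
Product: 12 bromo-oxepene ketal (C17=C18(Br), C19(CH3)2), via dibromocyclopropane 11 (not isolated)
Conditions: 10, KOtBu, pentane, −20 → 0 °C; filter, concentrate cold; Me3Al, CH2Cl2, −78 → 0 °C
Reagents that add atoms: trimethylaluminium, C[Al](C)C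
Why: Proposed new method: dibromocarbene (α-elimination of bromoform) adds cheletropically to the electron-rich C17=C19 enol ether, the only C=C present, from the face opposite the axial C15 methyl to give 11; Me3Al then abstracts the endo bromide while the C17–C19 bond opens in a disrotatory 2π-electrocyclic fashion assisted by the O20 lone pair, and the bromoaluminate formed transfers methyl to the oxocarbenium carbon C19 of the 2-bromoallyl cation. The closest known reactions are the thermal or silver-promoted ring expansion of gem-dihalocyclopropanated glycals and dihydropyrans to 2-halo-oxepenes with oxygen nucleophiles and the Me3Al methylation of cyclic ketals through oxocarbenium ions; using one organoaluminium reagent as ionising agent and carbon nucleophile is the new element. The oxepene ring is not closed by cyclisation but arises by one-carbon enlargement of the dihydropyran, C18 being inserted between C17 and C19. No stereocentre is created in the product (C19 becomes gem-dimethyl) and the ring-fusion centres C15 and C21 are not involved. The step needs capture at C19 and not at C17, and no proton loss from the C19 methyl: the ring oxygen localises the charge on C19, and the non-basic, ion-paired methyl donor at low temperature should outrun elimination.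

Step 6
Reactants: 12 bromo-oxepene ketal
Product: 14 oxepanone ketal (C18≡C7 ketone), via alkenyl boronate 13 (not isolated)
Conditions: B2pin2, PdCl2(dppf), KOAc, dioxane, 80 °C; NaBO3·4H2O, THF–H2O, rt
Reagents that add atoms: sodium perborate, [Na+].[O-]OB=O; bis(pinacolato)diboron, CC1(C)OB(OC1(C)C)B1OC(C)(C)C(C)(C)O1 (boron of 13 only)
Why: Miyaura borylation of the alkenyl bromide and oxidation of the alkenyl boronate give the enol and hence the ketone; palladium inserts only into the C–Br bond and the ketal is inert.

Step 7
Reactants: 14 oxepanone ketal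
Product: 15 (7S)-hydroxy oxepane ketal
Conditions: (R)-Me-CBS (1 equiv), BH3·SMe2, THF, −20 °C
Reagents that add atoms: none
Why: CBS reduction in which the quaternary oxygen-bearing C6 is the large and C8H2 the small group should deliver the (7S)-alcohol under reagent control.

Step 8
Reactants: 15 alcohol
Product: 16 O7-TBS ether
Conditions: TBSOTf, 2,6-lutidine, CH2Cl2, −78 → 0 °C
Reagents that add atoms: tert-butyldimethylsilyl triflate, CC(C)(C)[Si](C)(C)OS(=O)(=O)C(F)(F)F
Why: Silyl triflate silylation of the hindered secondary alcohol gives an ether that survives the enolate, organometallic and acylation steps and is removed last.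

Step 9
Reactants: 16 silyl ether ketal
Product: 17 left-half ketone (C1=O)
Conditions: PPTS, acetone–H2O, 55 °C
Reagents that add atoms: water, O
Why: Acid-catalysed hydrolysis of the dioxolane, which the secondary TBS ether and the ring ether tolerate under PPTS.

Step 10
Reactants: 17 ketone
Product: 19 left-half enone (C1=O, C2=C3), via silyl enol ether 18 (not isolated)
Conditions: LDA, THF, −78 °C; TMSCl; Pd(OAc)2, MeCN, rt
Reagents that add atoms: none
Why: Saegusa–Ito oxidation: LDA removes the unhindered C2 proton (C11 is neopentylic) and Pd(II) dehydrosilylates the kinetic enol ether, giving an enone in which C11 is the only enolisable carbon.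

Step 11
Reactants: 12 bromo-oxepene ketal
Product: 20 right-half ketone (C24=O)
Conditions: PPTS, acetone–H2O, 55 °C
Reagents that add atoms: water, O
Why: Acid-catalysed dioxolane hydrolysis under conditions too mild to ionise the bromine-deactivated allylic ring ether.

Step 12
Reactants: 20 ketone
Product: 22 right-half enone (C24=O, C22=C23), via silyl enol ether 21 (not isolated)
Conditions: LDA, THF, −78 °C; TMSCl; Pd(OAc)2 (stoichiometric, phosphine-free), MeCN, rt
Reagents that add atoms: none
Why: Saegusa–Ito oxidation through the kinetic C23 enol ether as in step 10; phosphine-free Pd(II) should leave the alkenyl bromide alone.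

Step 13
Reactants: 22 enone; 23 2,2-dimethoxyacetaldehyde
Product: 26 (Z)-alkylidene dienone (C14=C13), via aldol adduct 24 (not isolated), via mesylate 25 (not isolated)
Conditions: LDA, THF, −78 °C; 23; MsCl, Et3N, −78 °C → rt
Reagents that add atoms: none
Why: Directed aldol condensation: the cross-conjugated lithium enolate can only form at C14 (C23 is vinylic), it adds to the non-enolisable aldehyde, and mesylation with E1cB elimination gives the alkylidene ketone, so the configurations of 24 are irrelevant.

Step 14
Reactants: 26 dienone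
Product: 27 saturated ketone (14S) with CH2CH(OMe)2 chain
Conditions: [(Ph3P)CuH]6, THF–benzene, H2O (3 equiv), rt
Reagents that add atoms: none
Why: Copper hydride conjugate reduction (Stryker's reagent) saturates both enone double bonds and spares the bromoalkene and acetal; the C14 enolate is protonated axially on the face opposite the axial C15 methyl, which places the chain equatorial and is also the more stable epimer.

Step 15
Reactants: 27 ketone
Product: 28 exocyclic methylene (C24=CH2)
Conditions: Ph3PCH3Br, KOtBu, toluene, 80 °C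
Reagents that add atoms: methyltriphenylphosphonium bromide, C[P+](c1ccccc1)(c1ccccc1)c1ccccc1.[Br-]
Why: Wittig methylenation under hot, alkoxide-generated ylide conditions suited to hindered ketones; C14 is already the thermodynamic epimer, so reversible enolisation does no harm.

Step 16
Reactants: 28 methylene compound
Product: 29 spiro-epoxide (oxygen equatorial, anti to the C15 methyl)
Conditions: mCPBA, NaHCO3, CH2Cl2, 0 °C
Reagents that add atoms: 3-chloroperbenzoic acid, OOC(=O)c1cccc(Cl)c1
Why: Prilezhaev epoxidation of the 1,1-disubstituted alkene (the bromoalkene is too electron-poor); the axial face of C24 is blocked by the syn-axial C15 methyl, so the peracid attacks equatorially, as with 8(17)-ene labdanes.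

Step 17
Reactants: 29 epoxide
Product: 30 tertiary alcohol (24S; OH equatorial, CH3 axial)
Conditions: LiEt3BH, THF, 0 °C
Reagents that add atoms: none
Why: SN2 hydride opening at the unhindered CH2 terminus turns the epoxide into the axial methyl and equatorial tertiary alcohol of the target.

Step 18
Reactants: 30 tertiary alcohol
Product: 31 C24 acetate
Conditions: Ac2O, DMAP, Et3N, CH2Cl2, 40 °C
Reagents that add atoms: acetic anhydride, CC(=O)OC(C)=O
Why: DMAP-catalysed acylation of the equatorial tertiary alcohol installs the C24 acetate and prevents lactol formation when the aldehyde is released.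

Step 19
Reactants: 31 acetal
Product: 32 right-half aldehyde (C12=O)
Conditions: TsOH·H2O (cat.), acetone–H2O, rt
Reagents that add atoms: water, O
Why: Acid-catalysed hydrolysis of the acyclic dimethyl acetal is much faster than any reaction of the tertiary acetate or the ring ether.

Step 20
Reactants: 19 left-half enone; 32 right-half aldehyde
Product: 35 coupled (Z)-dienone (C11=C12), via aldol adduct 33 (not isolated), via mesylate 34 (not isolated)
Conditions: 19, LDA, THF, −78 °C; 32; MsCl, Et3N, −78 °C → rt
Reagents that add atoms: none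
Why: Directed aldol condensation as in step 13: the enone enolate is regiospecific for C11, should add to the aldehyde faster than it deprotonates it at −78 °C, and mesylation with E1cB elimination joins the halves through C11=C12.

Step 21
Reactants: 35 dienone
Product: 36 coupled C1 ketone (11S)
Conditions: [(Ph3P)CuH]6, THF–benzene, H2O (3 equiv), rt
Reagents that add atoms: none
Why: Stryker conjugate reduction of both enone double bonds, with axial protonation of the C11 enolate anti to the C10 methyl placing the C12 chain equatorial as at C14.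

Step 22
Reactants: 36 ketone
Product: 38 C1,C24-diacetate bromoalkene, via tertiary alkoxide 37 (not isolated)
Conditions: MeLi, CeCl3, THF, −78 °C; Ac2O, DMAP, −78 °C → rt
Reagents that add atoms: methyllithium, [Li]C; acetic anhydride, CC(=O)OC(C)=O
Why: Organocerium 1,2-addition to the hindered, enolisable ketone: axial attack is blocked by the syn-axial C10 methyl, so methyl enters equatorially and the alkoxide is axial (1R); acylating the alkoxide in the same flask gives the C1 acetate and would restore the C24 acetate had it been cleaved.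

Step 23
Reactants: 38 bromoalkene
Product: 40 C18 ketone (O7-TBS), via alkenyl boronate 39 (not isolated)
Conditions: B2pin2, PdCl2(dppf), KOAc, dioxane, 80 °C; NaBO3·4H2O, THF–H2O, rt
Reagents that add atoms: sodium perborate, [Na+].[O-]OB=O; bis(pinacolato)diboron, CC1(C)OB(OC1(C)C)B1OC(C)(C)C(C)(C)O1 (boron of 39 only)
Why: Miyaura borylation and boronate oxidation as in step 6 unmask the C18 ketone under conditions that spare the tertiary acetates and the silyl ether.

Step 24
Reactants: 40 silyl ether
Product: 41 CNP0298533.1
Conditions: HF·pyridine, THF–pyridine, 0 °C → rt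
Reagents that add atoms: none
Why: Fluoride-driven desilylation frees the C7 hydroxyl; the tertiary acetates and the ketone are stable to buffered HF.

**Compound list**

1 | 7-methyl-1,4-dioxaspiro[4.5]decan-8-one (racemic) | CC1CC2(CCC1=O)OCCO2 | starting material
2 | methyl acrylate | C=CC(=O)OC | starting material
3 | N-[(1S)-1-phenylethyl] ketimine of 1 (equilibrates with its secondary enamine) | C[C@H](N=C1CCC2(OCCO2)CC1C)c1ccccc1 | intermediate
4 | N-[(1S)-1-phenylethyl] ketimine of 5 (7S) | C[C@H](N=C1CCC2(OCCO2)C[C@]1(C)CCC(=O)OC)c1ccccc1 | intermediate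
5 | methyl 3-[(7S)-7-methyl-8-oxo-1,4-dioxaspiro[4.5]decan-7-yl]propanoate | O=C1CCC2(OCCO2)C[C@]1(C)CCC(=O)OC | intermediate
6 | methyl 3-[(7S,8S)-8-hydroxy-7-methyl-1,4-dioxaspiro[4.5]decan-7-yl]propanoate | O[C@H]1CCC2(OCCO2)C[C@]1(C)CCC(=O)OC | intermediate
7 | trans-fused δ-lactone (15S,21S): C19 lactone carbonyl, O20 on C21, angular CH3 on C15, C24 ethylene ketal | C1[C@]2(C)CCC(=O)O[C@H]2CCC13OCCO3 | intermediate
8 | ketene acetal triflate of 7 (C17=C19–OTf) | C1[C@]2(C)CC=C(OS(=O)(=O)C(F)(F)F)O[C@H]2CCC13OCCO3 | intermediate
9 | trans-fused 2-methyl dihydropyran (15S,21S), O20–C19(CH3)=C17, C24 ethylene ketal | C1[C@]2(C)CC=C(C)O[C@H]2CCC13OCCO3 | intermediate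
10 | bromoform | BrC(Br)Br | starting material
11 | 18,18-dibromocyclopropane adduct of 9 (CBr2 anti to the C15 methyl) | C1[C@]2(C)C[C@@H]3C(Br)(Br)[C@]3(C)O[C@H]2CCC14OCCO4 | intermediate
12 | trans-fused bromo-oxepene ketal (15S,21S): C17=C18(Br), C19(CH3)2, C24 ethylene ketal | C1[C@]2(C)CC=C(Br)C(C)(C)O[C@H]2CCC13OCCO3 | intermediate
13 | C18 pinacol boronate of 12 | C1[C@]2(C)CC=C(B3OC(C)(C)C(C)(C)O3)C(C)(C)O[C@H]2CCC14OCCO4 | intermediate
14 | trans-fused 2,2-dimethyloxepan-3-one ketal (left numbering: C7 ketone, C1 ketal) | C1[C@]2(C)CCC(=O)C(C)(C)O[C@H]2CCC13OCCO3 | intermediate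
15 | (7S)-alcohol of 14 | C1[C@]2(C)CC[C@H](O)C(C)(C)O[C@H]2CCC13OCCO3 | intermediate
16 | O7-TBS ether of 15 | C1[C@]2(C)CC[C@H](O[Si](C)(C)C(C)(C)C)C(C)(C)O[C@H]2CCC13OCCO3 | intermediate
17 | left-half ketone (C1=O; 4S,7S,10S; O7-TBS) | C1[C@]2(C)CC[C@H](O[Si](C)(C)C(C)(C)C)C(C)(C)O[C@H]2CCC1=O | intermediate
18 | C1(OTMS)=C2 silyl enol ether of 17 | C1[C@]2(C)CC[C@H](O[Si](C)(C)C(C)(C)C)C(C)(C)O[C@H]2CC=C1O[Si](C)(C)C | intermediate
19 | left-half enone (C1=O, C2=C3; 4S,7S,10S; O7-TBS) | C1[C@]2(C)CC[C@H](O[Si](C)(C)C(C)(C)C)C(C)(C)O[C@H]2C=CC1=O | intermediate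
20 | right-half ketone (C24=O) with bromo-oxepene (15S,21S) | C1[C@]2(C)CC=C(Br)C(C)(C)O[C@H]2CCC1=O | intermediate
21 | C24(OTMS)=C23 silyl enol ether of 20 | C1[C@]2(C)CC=C(Br)C(C)(C)O[C@H]2CC=C1O[Si](C)(C)C | intermediate
22 | right-half enone (C24=O, C22=C23) | C1[C@]2(C)CC=C(Br)C(C)(C)O[C@H]2C=CC1=O | intermediate
23 | 2,2-dimethoxyacetaldehyde | COC(OC)C=O | starting material
24 | C14 aldol adduct of 22 and 23 (diastereomers at C13 and C14) | COC(OC)C(O)C1[C@]2(C)CC=C(Br)C(C)(C)O[C@H]2C=CC1=O | intermediate
25 | C13 mesylate of 24 | COC(OC)C(OS(C)(=O)=O)C1[C@]2(C)CC=C(Br)C(C)(C)O[C@H]2C=CC1=O | intermediate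
26 | (Z)-C14=C13 alkylidene dienone with C12 dimethyl acetal | COC(OC)/C=C1/[C@]2(C)CC=C(Br)C(C)(C)O[C@H]2C=CC1=O | intermediate
27 | saturated C24 ketone (14S,15S,21S) with CH2CH(OMe)2 on C14 | COC(OC)C[C@H]1[C@]2(C)CC=C(Br)C(C)(C)O[C@H]2CCC1=O | intermediate
28 | C24 exocyclic methylene compound | COC(OC)C[C@H]1[C@]2(C)CC=C(Br)C(C)(C)O[C@H]2CCC1=C | intermediate
29 | C24 spiro-epoxide (O equatorial, CH2 axial) | COC(OC)C[C@H]1[C@]2(C)CC=C(Br)C(C)(C)O[C@H]2CC[C@]13OC3 | intermediate
30 | (24S)-tertiary alcohol (OH equatorial, CH3 axial) | COC(OC)C[C@H]1[C@]2(C)CC=C(Br)C(C)(C)O[C@H]2CC[C@]1(C)O | intermediate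
31 | C24 acetate of 30 | COC(OC)C[C@H]1[C@]2(C)CC=C(Br)C(C)(C)O[C@H]2CC[C@]1(C)OC(C)=O | intermediate
32 | right-half aldehyde (C12=O; 14S,15S,21S,24S) | O=CC[C@H]1[C@]2(C)CC=C(Br)C(C)(C)O[C@H]2CC[C@]1(C)OC(C)=O | intermediate
33 | C11–C12 aldol adduct of 19 and 32 (diastereomers at C11 and C12) | O=C1C=C[C@@H]2OC(C)(C)[C@@H](O[Si](C)(C)C(C)(C)C)CC[C@@]2(C)C1C(O)C[C@H]1[C@]2(C)CC=C(Br)C(C)(C)O[C@H]2CC[C@]1(C)OC(C)=O | intermediate
34 | C12 mesylate of 33 | O=C1C=C[C@@H]2OC(C)(C)[C@@H](O[Si](C)(C)C(C)(C)C)CC[C@@]2(C)C1C(OS(C)(=O)=O)C[C@H]1[C@]2(C)CC=C(Br)C(C)(C)O[C@H]2CC[C@]1(C)OC(C)=O | intermediate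
35 | coupled (Z)-C11=C12 dienone (C1=O, C2=C3) | O=C1C=C[C@@H]2OC(C)(C)[C@@H](O[Si](C)(C)C(C)(C)C)CC[C@@]2(C)/C1=C/C[C@H]1[C@]2(C)CC=C(Br)C(C)(C)O[C@H]2CC[C@]1(C)OC(C)=O | intermediate
36 | coupled saturated C1 ketone (11S) | O=C1CC[C@@H]2OC(C)(C)[C@@H](O[Si](C)(C)C(C)(C)C)CC[C@@]2(C)[C@@H]1CC[C@H]1[C@]2(C)CC=C(Br)C(C)(C)O[C@H]2CC[C@]1(C)OC(C)=O | intermediate
37 | (1R)-tertiary alkoxide (metal salt, drawn as lithium alkoxide) | [Li+].[O-][C@]1(C)CC[C@@H]2OC(C)(C)[C@@H](O[Si](C)(C)C(C)(C)C)CC[C@@]2(C)[C@@H]1CC[C@H]1[C@]2(C)CC=C(Br)C(C)(C)O[C@H]2CC[C@]1(C)OC(C)=O | intermediate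
38 | C1,C24-diacetate with C17=C18(Br) and O7-TBS | CC(=O)O[C@]1(C)CC[C@@H]2OC(C)(C)[C@@H](O[Si](C)(C)C(C)(C)C)CC[C@@]2(C)[C@@H]1CC[C@H]1[C@]2(C)CC=C(Br)C(C)(C)O[C@H]2CC[C@]1(C)OC(C)=O | intermediate
39 | C18 pinacol boronate of 38 | CC(=O)O[C@]1(C)CC[C@@H]2OC(C)(C)[C@@H](O[Si](C)(C)C(C)(C)C)CC[C@@]2(C)[C@@H]1CC[C@H]1[C@]2(C)CC=C(B3OC(C)(C)C(C)(C)O3)C(C)(C)O[C@H]2CC[C@]1(C)OC(C)=O | intermediate
40 | O7-TBS ether of the target (C18 ketone) | CC(=O)O[C@]1(C)CC[C@@H]2OC(C)(C)[C@@H](O[Si](C)(C)C(C)(C)C)CC[C@@]2(C)[C@@H]1CC[C@H]1[C@]2(C)CCC(=O)C(C)(C)O[C@H]2CC[C@]1(C)OC(C)=O | intermediate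
41 | CNP0298533.1 | CC(=O)O[C@]1(C)CC[C@@H]2OC(C)(C)[C@@H](O)CC[C@@]2(C)[C@@H]1CC[C@H]1[C@]2(C)CCC(=O)C(C)(C)O[C@H]2CC[C@]1(C)OC(C)=O | target

**Count and risks**

Total steps: 24. Longest linear sequence: 19 (steps 1–5, 11–19, 20–24); the left branch (steps 6–10) runs in parallel.

Steps most likely to fail:

Step 5 (proposed new method). The oxocarbenium ion may lose a proton from the C19 methyl to a bromodiene, methyl may be delivered to C17, or the cyclopropane may open before the aluminium reagent is present. Fallback with known reactions, setting out from 9: the carbene adduct 11 is made as before and isolated, then opened with AgOAc in methanol, so that methanol captures the cation to give the bromo-oxepene methyl ketal F1 (silver-promoted ring expansion with an oxygen nucleophile). Me3Al in CH2Cl2 at −78 → 0 °C then exchanges methoxy for methyl (ketal methylation), and the route is rejoined at 12.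

Step 20. The neopentylic C11 enolate may add too slowly, so that proton transfer from the enolisable aldehyde, retro-aldol cleavage or γ-deprotonation at C4 compete. Fallback, setting out from 19: LDA/TMSCl gives the 2-silyloxydiene F3 and NBS brominates it at C11 to the bromo enone F4. SmI2 (2 equiv, THF, −78 °C) in the presence of 32 then generates the enolate reductively under non-basic conditions (Reformatsky-type aldol) and gives aldol adduct 33. Mesylation and elimination as before return to 35.

Step 3. The ketene acetal triflate may decompose on formation or handling, or sulfonylation may occur on carbon. Fallback, setting out from 7: methylenation of the lactone carbonyl with dimethyltitanocene (toluene, 70 °C) gives the exocyclic enol ether F2. A trace of PPTS in benzene moves the double bond into the ring, and the route is rejoined at 9, replacing steps 3 and 4.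

Further compounds
F1 | step 5 | bromo-oxepene methyl ketal (C19 OCH3/CH3, both epimers) | C1[C@]2(C)CC=C(Br)C(C)(OC)O[C@H]2CCC13OCCO3
F2 | step 3 | exocyclic enol ether (C19=CH2) from lactone 7 | C1[C@]2(C)CCC(=C)O[C@H]2CCC13OCCO3
F3 | step 20 | 2-(trimethylsilyloxy)diene of 19 (C11=C1(OTMS)–C2=C3) | C1[C@]2(C)CC[C@H](O[Si](C)(C)C(C)(C)C)C(C)(C)O[C@H]2C=CC=1O[Si](C)(C)C
F4 | step 20 | C11-bromo enone (both C11 epimers) | BrC1[C@]2(C)CC[C@H](O[Si](C)(C)C(C)(C)C)C(C)(C)O[C@H]2C=CC1=O
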